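**Assumptions:** The target is (2R,3′E,7′E)-α-tocotrienol. Commercial geranylgeraniol is taken as the all-E isomer (≥90%). The chiral IDPi catalyst enantiomer and its 3,3′-aryl groups are chosen by screening to give 2R.

## Retrosynthetic overview
- α-Tocotrienol (**5**) is disconnected at the chroman C2–O bond. This is a proton-initiated, 6-endo hydroaryloxylation of the aryl-proximal trisubstituted alkene of 6-geranylgeranyl-trimethylhydroquinone (**3**), and it sets the quaternary C2 stereocentre.
- **3** is disconnected at the Ar–CH2 bond to trimethylhydroquinone (**1**) and geranylgeraniol (**2**), a Friedel–Crafts allylation at the only free aromatic C–H.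
- The aromatic ring is present from the start, and the pyran ring is formed last, in the enantiodetermining step. Both starting materials are achiral.

## Route

**Step 1**
Reactants: **1** 2,3,5-trimethylbenzene-1,4-diol (trimethylhydroquinone); **2** (2E,6E,10E)-geranylgeraniol
Product: **3** 2-[(2E,6E,10E)-3,7,11,15-tetramethylhexadeca-2,6,10,14-tetraen-1-yl]-3,5,6-trimethylbenzene-1,4-diol
Conditions: **1** (3 equiv), **2** (1 equiv), BF3·OEt2 (10 mol%), 1,4-dioxane, 15–25 °C, Ar, dark, short reaction time
Reagents that add atoms: none (BF3 is catalytic; water is lost)
Why: Friedel–Crafts allylation of the electron-rich hydroquinone at its single open ring position (ortho to an OH), via the allyl cation from **2**. Excess **1** and mild, short conditions favour the ring-open product, because allyl-cation formation is much faster than protonation of the unactivated alkenes. The E geometry of all three stereogenic alkenes is retained, and no stereocentre is formed.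

**Step 2**
Reactants: **3**; catalyst **4** (chiral IDPi, a confined imidodiphosphorimidate Brønsted acid)
Product: **5** (2R,3′E,7′E)-α-tocotrienol
Conditions: **4** (5 mol%), cyclohexane (0.01 M), 30–40 °C, 3–6 d, degassed, Ar, dark
Reagents that add atoms: none (intramolecular isomerisation; the catalyst is regenerated)
Why: Proposed new method: enantioselective Brønsted-acid hydroaryloxylation of a trisubstituted, unactivated alkene by a free phenol, inside a polyene, to form a tertiary aryl alkyl ether stereocentre. The IDPi protonates C2′ of the alkene nearest the arene in the Markovnikov sense. The phenol OH, H-bonded to the chiral IDPi anion, closes onto the tertiary carbon C3′ (6-endo), and the facial selectivity of this C–O bond formation sets C2 (R). The closest known reactions are IDPi-catalysed asymmetric hydroalkoxylation of unactivated alkenols, Brønsted-acid cyclisation of homofarnesol to Ambrox, and the tocopherol cyclase reaction. The distal alkenes have no internal nucleophile for a 6-membered closure, and their protonation is reversible. Only the proximal alkene is captured irreversibly by the phenol to give the aryl ether. The para-OH, the three ring methyls and the other three alkenes are untouched.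

## Compound list
1 | 2,3,5-trimethylbenzene-1,4-diol | Cc1cc(O)c(C)c(C)c1O | starting material
2 | (2E,6E,10E)-geranylgeraniol | CC(C)=CCC/C(C)=C/CC/C(C)=C/CC/C(C)=C/CO | starting material
3 | 2-geranylgeranyl-3,5,6-trimethylhydroquinone | CC(C)=CCC/C(C)=C/CC/C(C)=C/CC/C(C)=C/Cc1c(C)c(O)c(C)c(C)c1O | intermediate
4 | chiral IDPi Brønsted acid catalyst, parent framework (3,3′-aryl groups and binaphthyl axial configuration set by screening, so omitted) | FC(F)(F)S(=O)(=O)N=P1(Oc2ccc3ccccc3c2-c2c(O1)ccc1ccccc21)NP1(=NS(=O)(=O)C(F)(F)F)Oc2ccc3ccccc3c2-c2c(O1)ccc1ccccc21 | starting material (catalyst, used in Step 2)
5 | (2R,3′E,7′E)-α-tocotrienol | CC(C)=CCC/C(C)=C/CC/C(C)=C/CC[C@]1(C)CCc2c(C)c(O)c(C)c(C)c2O1 | target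

## Step count
Total steps: 2. Longest linear sequence: 2.

## Three steps most likely to fail
1. **Step 2 (proposed new step), enantioselectivity and reactivity.** An unactivated trisubstituted alkene with a weakly nucleophilic phenol may give low ee or conversion. Fallback, using known chemistry: make racemic α-tocotrienol from **1** and **2** with a Lewis acid (the classical tocopherol-type condensation), acetylate, resolve by preparative chiral HPLC or SFC, then hydrolyse the acetate to give (2R).
2. **Step 1, Friedel–Crafts allylation.** Risks are O-allylation, competing polyene cyclisation, and premature racemic chroman closure. Fallback: a Naruta-type coupling of 2,3,5-trimethylbenzoquinone with geranylgeranyl-tributylstannane and BF3, followed by Na2S2O4 reduction, to give **3** regioselectively.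
3. **Step 2, second failure mode: chemoselectivity.** Protonation of the distal alkenes could lead to polyene cyclisation by-products. Fallback: a chiral-pool route from enantiopure (S)-Trolox, built up to the tocotrienol side chain by known homologation and olefination, which avoids acid activation of the polyene altogether.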